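**Retrosynthetic overview**
1. Both 3-methylbut-2-enyl groups come last, by cross-metathesis of C-allyl groups: the 6-allyl from Claisen rearrangement of a 5-O-allyl ether, the 3'-allyl from Stille coupling of a 3'-bromide. The catechol MOM ethers are removed in the final step.
2. Furan ring (third ring formed): oxidative C-2/O-2' closure of a 2'-hydroxyisoflavone with DDQ, done before any allyl or prenyl group is present.
3. Pyranone ring (second): isoflavone from a chalcone by oxidative 1,2-aryl shift and acid cyclisation. The chalcone C–C bond comes from a Claisen–Schmidt aldol condensation that joins ring-A ketone 5 and ring-B aldehyde 9.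
4. Dimethylpyran ring (first): propargyl-ether Claisen rearrangement and electrocyclisation on phloroacetophenone; ring B comes from 2,4,5-trihydroxybenzaldehyde.

Assumption: the target SMILES has no stereocentre or other stereogenic element, so the compound is achiral and no enantiocontrol is needed; the only defined geometry in the route is the (E)-chalcone.

Locants for 13–22 are isoflavone locants (O-1, C-2 to C-8 on the chromenone, C-1' to C-6' on ring B). "Pyrano[2'',3'':7,8]" means a 2,2-dimethyl-2H-pyran fused through O-7 and C-8. "Coumaronochromone" means the isoflavone with O-2' bonded to C-2.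

**Route**

Step 1
Reactants: 1 2,4,6-trihydroxyacetophenone
Product: 2 1-[2,6-dihydroxy-4-(2-methylbut-3-yn-2-yloxy)phenyl]ethanone
Conditions: 3-chloro-3-methylbut-1-yne (1.1 equiv), DBU (1.2 equiv), CuCl2·2H2O (1 mol%), MeCN, −5 to 0 °C
Reagents that add atoms: 3-chloro-3-methylbut-1-yne, CC(C)(Cl)C#C
Why: Copper-catalysed O-propargylation (Williamson-type etherification) takes the most acidic 4-hydroxyl para to the acetyl group, while the two ortho-hydroxyls are held back by hydrogen bonding to and shielding by the carbonyl, so one equivalent of the tertiary chloride gives the 4-ether.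

Step 2
Reactants: 2 1-[2,6-dihydroxy-4-(2-methylbut-3-yn-2-yloxy)phenyl]ethanone
Product: 3 1-[2-(allyloxy)-6-hydroxy-4-(2-methylbut-3-yn-2-yloxy)phenyl]ethanone
Conditions: allyl bromide (1.1 equiv), K2CO3, acetone, reflux
Reagents that add atoms: allyl bromide, C=CCBr
Why: Williamson etherification of one of the two equivalent ortho-hydroxyls; the remaining one is locked in the hydrogen bond to the acetyl oxygen and is not alkylated under these mild conditions.

Step 3
Reactants: 3 1-[2-(allyloxy)-6-hydroxy-4-(2-methylbut-3-yn-2-yloxy)phenyl]ethanone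
Product: 5 1-[7-(allyloxy)-5-hydroxy-2,2-dimethyl-2H-chromen-6-yl]ethanone, via ortho-allenylphenol 4 (not isolated)
Conditions: xylenes, 135 °C, 8 h, Ar
Reagents that add atoms: none
Why: Aromatic propargyl Claisen rearrangement followed by 1,5-hydrogen shift and oxa-6π electrocyclisation; the hydrogen-bonded chelate fixes the arene double bond toward the carbon next to the free hydroxyl so the [3,3] shift goes there, and 135 °C is below the temperature at which the allyl ether rearranges.

Step 4
Reactants: 6 2,4,5-trihydroxybenzaldehyde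
Product: 7 2-hydroxy-4,5-bis(methoxymethoxy)benzaldehyde
Conditions: MOMCl (2.2 equiv), i-Pr2NEt, CH2Cl2/DMF, 0 °C to rt
Reagents that add atoms: chloromethyl methyl ether, COCCl
Why: Etherification of the two free hydroxyls as MOM acetals; the 2-hydroxyl hydrogen-bonded to the aldehyde stays untouched.

Step 5
Reactants: 7 2-hydroxy-4,5-bis(methoxymethoxy)benzaldehyde
Product: 8 3-bromo-2-hydroxy-4,5-bis(methoxymethoxy)benzaldehyde
Conditions: NBS (1.05 equiv), MeCN, 0 °C, dark
Reagents that add atoms: N-bromosuccinimide, O=C1CCC(=O)N1Br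
Why: Electrophilic aromatic bromination occurs at C-3, ortho to the free phenol and to the 4-OMOM group, because the para position is occupied and C-6 is deactivated by the adjacent formyl group.

Step 6
Reactants: 8 3-bromo-2-hydroxy-4,5-bis(methoxymethoxy)benzaldehyde
Product: 9 2-(allyloxy)-3-bromo-4,5-bis(methoxymethoxy)benzaldehyde
Conditions: allyl bromide (1.5 equiv), K2CO3, DMF, 50 °C
Reagents that add atoms: allyl bromide, C=CCBr
Why: Williamson etherification masks O-2 with a group that withstands base, the oxidative rearrangement and acid and is later removed without acid.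

Step 7
Reactants: 5 1-[7-(allyloxy)-5-hydroxy-2,2-dimethyl-2H-chromen-6-yl]ethanone; 9 2-(allyloxy)-3-bromo-4,5-bis(methoxymethoxy)benzaldehyde
Product: 11 (E)-1-[7-(allyloxy)-5-hydroxy-2,2-dimethyl-2H-chromen-6-yl]-3-[2-(allyloxy)-3-bromo-4,5-bis(methoxymethoxy)phenyl]prop-2-en-1-one, via aldol adduct 10 (not isolated)
Conditions: KOH (50% aq, 10 equiv), EtOH, rt, 36 h; then cold dilute HCl to pH 5–6
Reagents that add atoms: none
Why: Claisen–Schmidt aldol condensation: the potassium enolate of methyl ketone 5 adds to the non-enolisable aldehyde 9 and the aldol loses water (E1cB) to give the conjugated enone with the thermodynamic (E) geometry, while MOM and allyl ethers, the aryl bromide and the chromene are inert to hydroxide.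

Step 8
Reactants: 11 (E)-chalcone
Product: 12 1-[7-(allyloxy)-5-hydroxy-2,2-dimethyl-2H-chromen-6-yl]-2-[2-(allyloxy)-3-bromo-4,5-bis(methoxymethoxy)phenyl]-3,3-dimethoxypropan-1-one (racemic)
Conditions: Tl(NO3)3·3H2O (1.05 equiv), MeOH/HC(OMe)3 (3:1), 0 °C to rt, 1–2 h
Reagents that add atoms: methanol, CO
Why: Oxidative 1,2-aryl migration of the chalcone (trivalent thallium adds to the enone, methanol adds at the benzylic carbon and the electron-rich trialkoxyaryl ring shifts as thallium leaves) gives the β-keto acetal; with 1.05 equivalents at low temperature the aryl-activated enone is expected to react ahead of the inductively deactivated allyl ethers and the acyl-deactivated chromene.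

Step 9
Reactants: 12 β-keto dimethyl acetal
Product: 13 5,2'-bis(allyloxy)-3'-bromo-4',5'-dihydroxy-6'',6''-dimethylpyrano[2'',3'':7,8]isoflavone
Conditions: 3 M HCl in MeOH, 60 °C, 2 h, N2
Reagents that add atoms: none
Why: Acid-catalysed acetal ionisation, attack by the free ring-A hydroxyl and loss of methanol (cyclodehydration to the chromen-4-one) with cleavage of the MOM acetals; the other ortho oxygen carries the acid-stable allyl group, so only the hydroxyl next to the chromene carbon can close, which fixes the angular pyran fusion.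

Step 10
Reactants: 13 isoflavone catechol
Product: 14 5,2'-bis(allyloxy)-3'-bromo-4',5'-bis(methoxymethoxy)-6'',6''-dimethylpyrano[2'',3'':7,8]isoflavone
Conditions: MOMCl (3 equiv), i-Pr2NEt, CH2Cl2, 0 °C to rt
Reagents that add atoms: chloromethyl methyl ether, COCCl
Why: Etherification of the two catechol hydroxyls (the only free OH groups) restores MOM acetals, which mask the catechol during the oxidation and come off under mild acid at the end.

Step 11
Reactants: 14 bis-MOM isoflavone
Product: 15 3'-bromo-5,2'-dihydroxy-4',5'-bis(methoxymethoxy)-6'',6''-dimethylpyrano[2'',3'':7,8]isoflavone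
Conditions: Pd(PPh3)4 (5 mol%), morpholine (10 equiv), THF, rt
Reagents that add atoms: none
Why: Tsuji–Trost deallylation: zerovalent palladium ionises both aryl allyl ethers to π-allyl complexes that morpholine captures, freeing 5-OH and 2'-OH at room temperature, where the hindered electron-rich aryl bromide does not undergo oxidative addition.

Step 12
Reactants: 15 2'-hydroxyisoflavone
Product: 16 3'-bromo-5-hydroxy-4',5'-bis(methoxymethoxy)-6'',6''-dimethylpyrano[2'',3'':7,8]coumaronochromone
Conditions: DDQ (1.5 equiv), dry 1,4-dioxane, rt to 50 °C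
Reagents that add atoms: none
Why: DDQ-mediated oxidative cyclisation (dehydrogenative C–O bond formation) joins the electron-rich 2'-phenol oxygen to C-2 and removes two hydrogens to give the furan; no allyl or prenyl group is present, the chromene has no abstractable allylic hydrogen, the catechol is masked and the 5-OH is deactivated by chelation.

Step 13
Reactants: 16 3'-bromo coumaronochromone
Product: 17 3'-allyl-5-hydroxy-4',5'-bis(methoxymethoxy)-6'',6''-dimethylpyrano[2'',3'':7,8]coumaronochromone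
Conditions: allyltributylstannane (1.5 equiv), Pd(P(t-Bu)3)2 (5 mol%), CsF (2.2 equiv), 1,4-dioxane, 100 °C
Reagents that add atoms: allyltributylstannane, C=CC[Sn](CCCC)(CCCC)CCCC
Why: Stille cross-coupling: the bulky electron-rich phosphine lets palladium insert into the di-ortho-oxygenated aryl bromide and fluoride-assisted allyl transfer from tin puts the allyl group at C-3', the position fixed by the bromination in step 5.

Step 14
Reactants: 17 3'-allyl coumaronochromone
Product: 18 3'-allyl-5-(allyloxy)-4',5'-bis(methoxymethoxy)-6'',6''-dimethylpyrano[2'',3'':7,8]coumaronochromone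
Conditions: allyl bromide (3 equiv), K2CO3, DMF, 60 °C
Reagents that add atoms: allyl bromide, C=CCBr
Why: Williamson etherification of the only free hydroxyl; carbonate in DMF with excess allyl bromide overcomes the hydrogen bond to the carbonyl.

Step 15
Reactants: 18 5-O-allyl ether
Product: 20 6,3'-diallyl-5-hydroxy-4',5'-bis(methoxymethoxy)-6'',6''-dimethylpyrano[2'',3'':7,8]coumaronochromone, via ortho-dienone 19 (not isolated)
Conditions: N,N-diethylaniline, 195 °C, 3 h, Ar
Reagents that add atoms: none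
Why: Aromatic Claisen rearrangement ([3,3]-sigmatropic shift, then tautomerisation of the dienone): C-6 is the only free ortho position of the 5-O-allyl ether, so the allyl group is delivered there and the chelated 5-OH is regenerated.

Step 16
Reactants: 20 6,3'-diallyl compound
Product: 21 5-hydroxy-4',5'-bis(methoxymethoxy)-6,3'-bis(3-methylbut-2-enyl)-6'',6''-dimethylpyrano[2'',3'':7,8]coumaronochromone
Conditions: second-generation Grubbs catalyst RuCl2(=CHPh)(H2IMes)(PCy3) (2 × 5 mol%), 2-methylbut-2-ene/CH2Cl2 (1:3), 40 °C, sealed tube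
Reagents that add atoms: 2-methylbut-2-ene, CC=C(C)C
Why: Olefin cross-metathesis of both terminal allyl groups with excess 2-methylbut-2-ene converts them into 3-methylbut-2-enyl groups with loss of propene; the cis-disubstituted chromene alkene next to a quaternary carbon does not take part.

Step 17
Reactants: 21 bis-MOM ether
Product: 22 5,4',5'-trihydroxy-6,3'-bis(3-methylbut-2-enyl)-6'',6''-dimethylpyrano[2'',3'':7,8]coumaronochromone (CNP0329721.0)
Conditions: 3 M aq HCl/MeOH/THF (1:4:1), rt to 40 °C, N2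
Reagents that add atoms: none
Why: Acid-catalysed acetal cleavage removes both MOM ethers under conditions too mild to cyclise the ortho-prenyl phenols or add to the alkenes, giving the achiral target.

**Compound list**
1 | 2,4,6-trihydroxyacetophenone | CC(=O)c1c(O)cc(O)cc1O | starting material
2 | 1-[2,6-dihydroxy-4-(2-methylbut-3-yn-2-yloxy)phenyl]ethanone | CC(=O)c1c(O)cc(OC(C)(C)C#C)cc1O | intermediate
3 | 1-[2-(allyloxy)-6-hydroxy-4-(2-methylbut-3-yn-2-yloxy)phenyl]ethanone | CC(=O)c1c(O)cc(OC(C)(C)C#C)cc1OCC=C | intermediate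
4 | 1-[2-(allyloxy)-4,6-dihydroxy-5-(3-methylbuta-1,2-dienyl)phenyl]ethanone (ortho-allenylphenol, not isolated) | CC(=O)c1c(O)c(C=C=C(C)C)c(O)cc1OCC=C | intermediate
5 | 1-[7-(allyloxy)-5-hydroxy-2,2-dimethyl-2H-chromen-6-yl]ethanone | CC(=O)c1c(O)c2C=CC(C)(C)Oc2cc1OCC=C | intermediate
6 | 2,4,5-trihydroxybenzaldehyde | O=Cc1cc(O)c(O)cc1O | starting material
7 | 2-hydroxy-4,5-bis(methoxymethoxy)benzaldehyde | O=Cc1cc(OCOC)c(OCOC)cc1O | intermediate
8 | 3-bromo-2-hydroxy-4,5-bis(methoxymethoxy)benzaldehyde | O=Cc1cc(OCOC)c(OCOC)c(Br)c1O | intermediate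
9 | 2-(allyloxy)-3-bromo-4,5-bis(methoxymethoxy)benzaldehyde | O=Cc1cc(OCOC)c(OCOC)c(Br)c1OCC=C | intermediate
10 | 1-[7-(allyloxy)-5-hydroxy-2,2-dimethyl-2H-chromen-6-yl]-3-[2-(allyloxy)-3-bromo-4,5-bis(methoxymethoxy)phenyl]-3-hydroxypropan-1-one (racemic aldol adduct, not isolated) | O=C(CC(O)c1cc(OCOC)c(OCOC)c(Br)c1OCC=C)c1c(O)c2C=CC(C)(C)Oc2cc1OCC=C | intermediate
11 | (E)-1-[7-(allyloxy)-5-hydroxy-2,2-dimethyl-2H-chromen-6-yl]-3-[2-(allyloxy)-3-bromo-4,5-bis(methoxymethoxy)phenyl]prop-2-en-1-one | O=C(/C=C/c1cc(OCOC)c(OCOC)c(Br)c1OCC=C)c1c(O)c2C=CC(C)(C)Oc2cc1OCC=C | intermediate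
12 | 1-[7-(allyloxy)-5-hydroxy-2,2-dimethyl-2H-chromen-6-yl]-2-[2-(allyloxy)-3-bromo-4,5-bis(methoxymethoxy)phenyl]-3,3-dimethoxypropan-1-one (racemic) | COC(OC)C(C(=O)c1c(O)c2C=CC(C)(C)Oc2cc1OCC=C)c1cc(OCOC)c(OCOC)c(Br)c1OCC=C | intermediate
13 | 5,2'-bis(allyloxy)-3'-bromo-4',5'-dihydroxy-6'',6''-dimethylpyrano[2'',3'':7,8]isoflavone | O=c1c(-c2cc(O)c(O)c(Br)c2OCC=C)coc2c3C=CC(C)(C)Oc3cc(OCC=C)c12 | intermediate
14 | 5,2'-bis(allyloxy)-3'-bromo-4',5'-bis(methoxymethoxy)-6'',6''-dimethylpyrano[2'',3'':7,8]isoflavone | O=c1c(-c2cc(OCOC)c(OCOC)c(Br)c2OCC=C)coc2c3C=CC(C)(C)Oc3cc(OCC=C)c12 | intermediate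
15 | 3'-bromo-5,2'-dihydroxy-4',5'-bis(methoxymethoxy)-6'',6''-dimethylpyrano[2'',3'':7,8]isoflavone | O=c1c(-c2cc(OCOC)c(OCOC)c(Br)c2O)coc2c3C=CC(C)(C)Oc3cc(O)c12 | intermediate
16 | 3'-bromo-5-hydroxy-4',5'-bis(methoxymethoxy)-6'',6''-dimethylpyrano[2'',3'':7,8]coumaronochromone | O=c1c2c(O)cc3OC(C)(C)C=Cc3c2oc2oc3c(Br)c(OCOC)c(OCOC)cc3c12 | intermediate
17 | 3'-allyl-5-hydroxy-4',5'-bis(methoxymethoxy)-6'',6''-dimethylpyrano[2'',3'':7,8]coumaronochromone | O=c1c2c(O)cc3OC(C)(C)C=Cc3c2oc2oc3c(CC=C)c(OCOC)c(OCOC)cc3c12 | intermediate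
18 | 3'-allyl-5-(allyloxy)-4',5'-bis(methoxymethoxy)-6'',6''-dimethylpyrano[2'',3'':7,8]coumaronochromone | O=c1c2c(OCC=C)cc3OC(C)(C)C=Cc3c2oc2oc3c(CC=C)c(OCOC)c(OCOC)cc3c12 | intermediate
19 | 6-allyl-5-oxo-5,6-dihydro tautomer of 20 (racemic ortho-dienone, not isolated) | C=CCC1C(=O)C2=C(OC3=C(C2=O)c2cc(OCOC)c(OCOC)c(CC=C)c2O3)C2=C1OC(C)(C)C=C2 | intermediate
20 | 6,3'-diallyl-5-hydroxy-4',5'-bis(methoxymethoxy)-6'',6''-dimethylpyrano[2'',3'':7,8]coumaronochromone | O=c1c2c(O)c(CC=C)c3OC(C)(C)C=Cc3c2oc2oc3c(CC=C)c(OCOC)c(OCOC)cc3c12 | intermediate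
21 | 5-hydroxy-4',5'-bis(methoxymethoxy)-6,3'-bis(3-methylbut-2-enyl)-6'',6''-dimethylpyrano[2'',3'':7,8]coumaronochromone | O=c1c2c(O)c(CC=C(C)C)c3OC(C)(C)C=Cc3c2oc2oc3c(CC=C(C)C)c(OCOC)c(OCOC)cc3c12 | intermediate
22 | 5,4',5'-trihydroxy-6,3'-bis(3-methylbut-2-enyl)-6'',6''-dimethylpyrano[2'',3'':7,8]coumaronochromone (CNP0329721.0, achiral) | CC(C)=CCc1c2c(c3oc4oc5c(CC=C(C)C)c(O)c(O)cc5c4c(=O)c3c1O)C=CC(C)(C)O2 | target

**Totals**
Total steps: 17. Longest linear sequence: 14 steps (1 → 2 → 3 → 5 → 11 → 12 → 13 → 14 → 15 → 16 → 17 → 18 → 20 → 21 → 22; the ring-B branch from 6 is equally long).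

**Steps most likely to fail, with fallbacks**

Step 8 (oxidative aryl shift in a molecule with three other alkenes and a free phenol). The fallback sets out from chalcone 11 and uses no electrophilic oxidant. The ring-A phenol is protected (MOMCl, NaH, THF) to give (E)-1-[7-(allyloxy)-5-(methoxymethoxy)-2,2-dimethyl-2H-chromen-6-yl]-3-[2-(allyloxy)-3-bromo-4,5-bis(methoxymethoxy)phenyl]prop-2-en-1-one F2. Nucleophilic Weitz–Scheffer epoxidation (30% H2O2, NaOH, MeOH/THF, 0 °C) touches only the enone and gives the racemic trans-epoxy ketone [7-(allyloxy)-5-(methoxymethoxy)-2,2-dimethyl-2H-chromen-6-yl]{3-[2-(allyloxy)-3-bromo-4,5-bis(methoxymethoxy)phenyl]oxiran-2-yl}methanone F3. BF3·OEt2 (CH2Cl2, −40 °C) opens the benzylic epoxide carbon and induces a 1,2-aroyl shift to the α-formyl deoxybenzoin 2-[2-(allyloxy)-3-bromo-4,5-bis(methoxymethoxy)phenyl]-3-[7-(allyloxy)-5-(methoxymethoxy)-2,2-dimethyl-2H-chromen-6-yl]-3-oxopropanal F4. Heating F4 in 3 M HCl/MeOH at 60 °C removes the MOM groups and cyclodehydrates, which comes back to the route at isoflavone 13.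

Step 12 (DDQ closure of the furan on a very electron-rich ring B). The fallback sets out from isoflavone 14 and replaces the oxidation by an addition–elimination at C-2. Alkaline ring opening (KOH, EtOH/H2O, reflux; loss of C-2 as formate) gives the deoxybenzoin 1-[7-(allyloxy)-5-hydroxy-2,2-dimethyl-2H-chromen-6-yl]-2-[2-(allyloxy)-3-bromo-4,5-bis(methoxymethoxy)phenyl]ethanone F5. Condensation with CS2 and MeI (Bu4NHSO4, aq NaOH/THF) rebuilds the pyranone with a leaving group, giving 5,2'-bis(allyloxy)-3'-bromo-4',5'-bis(methoxymethoxy)-2-(methylthio)-6'',6''-dimethylpyrano[2'',3'':7,8]isoflavone F6. Deallylation (Pd(PPh3)4, morpholine, THF, rt) gives 3'-bromo-5,2'-dihydroxy-4',5'-bis(methoxymethoxy)-2-(methylthio)-6'',6''-dimethylpyrano[2'',3'':7,8]isoflavone F7. K2CO3 in DMF at 80 °C lets the 2'-phenoxide displace methanethiolate at C-2, which comes back to the route at coumaronochromone 16.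

Step 3 (regiochemistry of the propargyl Claisen shift, and survival of the allyl ether at 135 °C). The fallback sets out from 2 and reverses the order of cyclisation and differentiation. Heating 2 itself (xylenes, 135 °C) can give only one chromene because its two ortho positions are equivalent, namely 1-(5,7-dihydroxy-2,2-dimethyl-2H-chromen-6-yl)ethanone F1. Mono-allylation (allyl bromide 1.0 equiv, K2CO3, acetone, rt) at the less hindered 7-hydroxyl, with the regioisomer removed by chromatography and the assignment made by NOE between OCH2 and H-8, comes back to the route at 5.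

Further compounds
F1 | step 3 | 1-(5,7-dihydroxy-2,2-dimethyl-2H-chromen-6-yl)ethanone | CC(=O)c1c(O)cc2OC(C)(C)C=Cc2c1O
F2 | step 8 | (E)-1-[7-(allyloxy)-5-(methoxymethoxy)-2,2-dimethyl-2H-chromen-6-yl]-3-[2-(allyloxy)-3-bromo-4,5-bis(methoxymethoxy)phenyl]prop-2-en-1-one | O=C(/C=C/c1cc(OCOC)c(OCOC)c(Br)c1OCC=C)c1c(OCOC)c2C=CC(C)(C)Oc2cc1OCC=C
F3 | step 8 | racemic trans-epoxy ketone [7-(allyloxy)-5-(methoxymethoxy)-2,2-dimethyl-2H-chromen-6-yl]{3-[2-(allyloxy)-3-bromo-4,5-bis(methoxymethoxy)phenyl]oxiran-2-yl}methanone ((2R,3S) enantiomer drawn) | O=C([C@@H]1O[C@H]1c1cc(OCOC)c(OCOC)c(Br)c1OCC=C)c1c(OCOC)c2C=CC(C)(C)Oc2cc1OCC=C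
F4 | step 8 | 2-[2-(allyloxy)-3-bromo-4,5-bis(methoxymethoxy)phenyl]-3-[7-(allyloxy)-5-(methoxymethoxy)-2,2-dimethyl-2H-chromen-6-yl]-3-oxopropanal (racemic) | O=CC(C(=O)c1c(OCOC)c2C=CC(C)(C)Oc2cc1OCC=C)c1cc(OCOC)c(OCOC)c(Br)c1OCC=C
F5 | step 12 | 1-[7-(allyloxy)-5-hydroxy-2,2-dimethyl-2H-chromen-6-yl]-2-[2-(allyloxy)-3-bromo-4,5-bis(methoxymethoxy)phenyl]ethanone | O=C(Cc1cc(OCOC)c(OCOC)c(Br)c1OCC=C)c1c(O)c2C=CC(C)(C)Oc2cc1OCC=C
F6 | step 12 | 5,2'-bis(allyloxy)-3'-bromo-4',5'-bis(methoxymethoxy)-2-(methylthio)-6'',6''-dimethylpyrano[2'',3'':7,8]isoflavone | CSc1oc2c3C=CC(C)(C)Oc3cc(OCC=C)c2c(=O)c1-c1cc(OCOC)c(OCOC)c(Br)c1OCC=C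
F7 | step 12 | 3'-bromo-5,2'-dihydroxy-4',5'-bis(methoxymethoxy)-2-(methylthio)-6'',6''-dimethylpyrano[2'',3'':7,8]isoflavone | CSc1oc2c3C=CC(C)(C)Oc3cc(O)c2c(=O)c1-c1cc(OCOC)c(OCOC)c(Br)c1O
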